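The data come from a simulation with made-up constants.

The charges in winter, dawn and dusk are the same, and what differs is the hour at which each enters. Winter is also the ash recipe carried on to 20 h. So the decision for the next run was which charge, if any, to hold back.

| flask | starting material | reagent | second substrate | free catalyst | remark | time |
|---|---|---|---|---|---|---|
| ash | 0.20 M | 0.40 M | 0.20 M | 9.2 mM | run made earlier |  |
| larch | 0.20 M | 0.60 M | 0.20 M | 9.2 mM | run made earlier |  |
| winter | 0.20 M | 0.400 M | 0.200 M | 9.2 mM | everything together at the start | 20 h |
| dawn | 0.20 M (fed, over 4.0 h) | 0.400 M | 0.200 M | 9.2 mM | all else is in the flask from the start; the feed brings no volume worth counting | 20 h |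
| dusk | 0.20 M | 0.400 M (fed, over 4.0 h) | 0.200 M | 9.2 mM | all else is in the flask from the start; the feed brings no volume worth counting | 20 h |

| run | time / h | target / % |
|---|---|---|
| ash | 2.00 | 11.8 |
| ash | 4.00 | 17.8 |
| ash | 6.00 | 18.9 |
| ash | 8.00 | 19.6 |
| ash | 10.0 | 21.2 |
| ash | 12.0 | 21.5 |
| larch | 0.417 | 5.8 |
| larch | 1.33 | 14.0 |
| larch | 2.00 | 16.6 |
| larch | 3.00 | 18.1 |
| larch | 5.00 | 21.8 |
| larch | 6.00 | 24.5 |

(scatter of a reading: 1 percentage point)

- the numbers in the tables scatter by 1 percentage point (one standard deviation)

* the flask that comes out highest in amount of target, in percent of the starting material charged, or "all alike" when all lie within 1.5 percentage points (winter / dawn / dusk / all alike)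
* target at the end, in percent of the starting material charged, winter
* target at the end, in percent of the starting material charged, dawn
* target at the end, in percent of the starting material charged, dusk

The ash run read 21.5 % at 12.0 h, and I took that reading as my estimate for winter. No run had followed the second substrate, so I set my scale at the statistical case, a selectivity factor of one: a catalyst blind to the two substrates divides its turns in proportion to their concentrations. On that scale, with both substrates together in winter at equal charge, the starting material gets 0.500 of the turns. Fed at a steady rate in dawn, and before any consumption, [starting material] averages 0.100 M over the feed. With [second substrate] held at its charge, the fraction falls to 0.333, which is lower. This I called the target share, the mean [starting material] divided by itself plus [second substrate]. Feeding reagent in dusk leaves the two substrates at their equal charge, so on that scale dusk keeps 0.500. The ash run had read 17.8 % at 4.00 h, 0.828 of its last reading, so I let the share over the feed stand for the whole of dawn and put dawn at 0.667 of winter, about 14.3 %, a loss of 7.2 percentage points, larger than the margin. I decided to keep the starting material in from the start, and I reckoned dusk level with winter.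

The forecast gave all alike, with 24.5 % for winter, 23.8 % for dawn and 23.5 % for dusk, holding that “Feeding over 4 h only delays things”, which parts from my reckoning on dawn.

Winter gave 18.2 %, dawn 13.4 % and dusk 20.5 %, so dusk came out highest.

    starting material + reagent + free catalyst → free catalyst + target (k = 27.1 M⁻² h⁻¹)
    2 reagent → self-condensation product (k = 0.445 M⁻¹ h⁻¹)
    starting material + target → side product (k = 0.247 M⁻¹ h⁻¹)
    2 free catalyst → spent catalyst (k = 0.690 M⁻¹ h⁻¹)
    second substrate + reagent + free catalyst → free catalyst + second product (k = 51.9 M⁻² h⁻¹)

Dawn over winter came to 0.736 against my 0.667, and the mean [starting material] in dawn over the first 4.0 h was 0.0933 M. I then counted the turns on starting material as target plus half the side product, since in these percentages each side product counts as two. Against second product, they made 0.296 of the turns on the two substrates in dawn by 20.0 h. With 0.34 M charged, the neighbour of dawn has a reckoned target share over the feed of 0.459, which is 1.38 times that of dawn, and its counted fraction by 20.0 h stood at 0.404, 1.36 times dawn's.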